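Core locants used throughout: five-membered ring C1–C2–C3–C4–C10, seven-membered ring C4–C5–C6–C7–C8–C9–C10. "β" is the face of the C10 methyl group, "α" the face of C4–H in the target. Bicyclic compounds are named on a bicyclo[5.3.0]decane core with these locants, not with von Baeyer locants.

## Analysis of the target

The target is a trans-fused bicyclo[5.3.0]dec-7-ene (a daucane-type hydroazulene). The five-membered ring is C1(OAc)–C2–C3(OH, i-Pr)–C4(H)–C10(CH3), the seven-membered ring is C4–C5(O-aroyl)–C6–C7(CH3)=C8–C9–C10, and the five stereocentres are 1S,3R,4S,5S,10R. The C10 methyl group and the C3 hydroxyl lie on the β face; C4–H and the C1 acetoxy group lie on the α face, so the ring fusion is trans and the two oxygens of the five-membered ring are trans to each other. The C5 ester is equatorial on the seven-membered ring: C5–H is anti to C4–H and syn-axial to the C10 methyl group, and the C5 oxygen is trans to the C3 hydroxyl. The sensitive points are two different esters beside a free phenol, a tertiary alcohol that is β to both C1 and C5 (a ketone at either carbon invites retro-aldol cleavage or dehydration, and the C5 ester can migrate), and a trisubstituted alkene that must not drift towards C6. The synthesis is hard because the quaternary C10 sits between two stereocentres at a trans 5–7 fusion, because C3, C4, C5 and C10 are contiguous, and because three oxygen functions of different kind must be told apart. The strategy rests on the seven-membered ring: an oxygen on C5, a C7=C8 double bond with a substituent on C7, and a fully substituted C10 are what a [3,3] shift of a cis-divinylcyclopropane leaves behind when the three-membered ring is C5–C6–C7, C5 carries an oxido group and the vinyl groups are C4=C10 and C8=C9.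

## Retrosynthetic reasoning

**Phenol and acetate (30 ⇒ 29 ⇒ 28).** The phenol is unmasked last from allyl ether 29 under neutral conditions that touch neither ester. The acetate is placed on the secondary C1 hydroxyl of diol 28; the tertiary C3 hydroxyl does not compete.

**C1 configuration (28 ⇒ 27 ⇒ 26 ⇒ 25).** The C1 oxygen is carried through the route as the β epimer, because on that face it steers the key step, and it is inverted late through ketone 27. An external hydride would come anti to the C10 methyl group and return the β alcohol, so the free β hydroxyl at C3 is used to deliver hydride to the β face, which gives the α alcohol of 28. For that reason both silyl ethers of 25 are removed together (26) before the oxidation, and the phenol protecting group of 25 cannot be a silyl group.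

**C5 ester (25 ⇒ 23 + 24).** The acyl–oxygen bond is cut. The aroyl group is attached only after all organolithium chemistry is finished; acid chloride 24 carries the phenol as an allyl ether that survives fluoride, oxidation and hydride.

**C7 methyl (23 ⇒ 22 ⇒ 20).** The C7–CH3 bond is cut back to enol triflate 22. The silyl enol ether of 20 holds the C7=C8 regiochemistry made in the key step, and it is converted into 22 without passing through a free C7 ketone, which could enolise on either side.

**C5 carbinol (20 ⇒ 19).** The C5 ketone is reduced before C7 is unmasked, so that a 1,3-diketone never arises. The equatorial alcohol is needed. A hydride reagent would approach anti to the angular methyl group and give the axial epimer, so the reduction is run under thermodynamic control.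

**Seven-membered ring (19 ⇒ 10 + 14).** The ring is cut at C6–C7 and C9–C10. These are the bonds that a [3+4] union can make in one flask: in ketone 10 the acetyl methyl group is C6 (nucleophilic as the enolate), C5 is electrophilic and C10 is the far end of the enone; in acylsilane 14, C7 is first electrophilic and, after silyl migration to oxygen, nucleophilic, and C9 is the alkene terminus. Cutting here leaves the whole five-membered ring, with C1 and C3 oxygenated and C3 configured, in one fragment and three carbons in the other. It returns C5 as a ketone and C7 as a silyl enol ether, so the two oxygens stay distinct, and it creates C10. The forward reaction must enolise 10 only at the methyl group, rearrange faster than the cyclopropanolate falls apart although C10 is fully substituted, bring C9 to the α face of C10, and end with C4–H on the α face.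

**Acylsilane (14 ⇒ 13 ⇒ 11).** The carbonyl is unmasked from the enol ether of silylallene 13, which comes from C-silylation of metalated methoxyallene 11. The tert-butyldimethylsilyl group still migrates in the Brook step and leaves an enol ether robust enough to be carried through a reduction.

**Acetyl group (10 ⇒ 9 ⇒ 7).** The bond between ring carbon C4 and the acetyl carbon C5 is cut. Halogen–lithium exchange on vinyl bromide 7 and addition to a two-carbon aldehyde give carbinol 9, which is oxidised; this is more dependable on so hindered an alkenyl carbon than direct acylation.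

**C3 carbinol (7 ⇒ 6 ⇒ 5).** The C3–isopropyl bond is cut. 1,2-Addition to bromo enone 5 from the face opposite the silyloxy group gives 6 with the two oxygens cis, which is the relationship the key step needs, and the only purchased stereocentre (C1) then controls C3.

**Bromo enone (5 ⇒ 3 ⇒ 2 ⇒ 1).** The bromine, the later attachment point of the acetyl group, comes from bromination–dehydrobromination of enone 3. The future C10 methyl group is introduced on enone 1 by conjugate addition, and the enone is restored from silyl enol ether 2 by dehydrogenation.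

## Alternatives that were turned down

Alternative 1: This cuts C9–C10 and C4–C5 of a six-membered ring that holds every carbon of the seven-membered ring except C6. An AlBr3-activated chiral oxazaborolidine would catalyse the Diels–Alder reaction of silyloxydiene A2 with the E-configured keto ester A3 to give cyclohexene A1.
- For it: one intermolecular step from two achiral partners makes the quaternary C10, fixes the trans relationship of the C10 methyl group and C4–H from the dienophile geometry, and sets the absolute configuration under catalyst control. On this point it is stronger than the chosen route, whose absolute configuration is bought with compound 1 and whose C10 is set under substrate control.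
- Against it: A1 is far from the target. C6 must still be inserted between C5 and C7. The five-membered ring must still be closed from the ester and the isopropyl ketone with C2 added, and C3 would be created late as a tertiary carbinol without an obvious control element. The endo adduct has the C5 oxygen cis to the acyl group on C4, which is the C5 epimer of the target. Two carbonyl groups on A3 also leave open which one the Lewis acid binds.
- Comparison: in place of catalyst control, the chosen strategy delivers the complete seven-membered ring, with C5 and C7 differentiated, on a five-membered ring that already carries C1 and C3, so no ring has to be built or enlarged after the key step.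

Alternative 2: This cuts C1–C10, so the five-membered ring is closed last onto a preformed cycloheptadiene. FeCl3 would promote 4π conrotatory closure of the pentadienyl cation from dienone A5, and loss of silicon would place the alkene at C1=C2 in enone A4.
- For it: electrocyclisation is a dependable way to a quaternary carbon and silicon decides where the double bond ends. In forming a bond at a fully substituted centre it is at least as secure as the [3,3] shift of the chosen route.
- Against it: A4 has neither the C3 isopropyl group nor the C3 and C1 oxygens. They would have to come from 1,2-addition at C3 and from hydration of C1=C2 with oxygen on the hindered C1, both with stereocontrol still to be found. The torquoselectivity, and with it C10, hangs on one silyloxy stereocentre at C5 that is allylic to the reacting alkene and open to ionisation by the Lewis acid; in A4 this centre is also the epimer of the target's C5. The seven-membered ring, the harder ring, must exist before the key step.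
- Comparison: the chosen strategy spends its key step on the seven-membered ring and brings C3 in fully formed from compound 6.

Alternative 3: This cuts C2–C3 late. Rh2(OAc)4 would turn diazoketone A7 into a carbene that inserts into the silyloxy-activated C3–H bond to give cyclopentanone A6 with retention at C3.
- For it: A6 is only a reduction, an acetylation and a desilylation from the target, the tertiary carbinol is derived stereospecifically from a secondary one, and 1,5-insertion is the favoured ring size. After its key step this route is shorter than the chosen one.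
- Against it: A7 must already contain the seven-membered ring with C4, C5 and the quaternary C10, so the difficult part is only moved upstream. The carbene also lies within reach of the C7=C8 alkene (cyclopropanation would close a five-membered ring as well) and of other C–H bonds, while the wanted bond is a hindered tertiary C–H.
- Comparison: the chosen strategy has a key step that makes the ring system and C10 itself, at the price of a longer but conventional functional-group endgame.

Key step: step 10

Remark on the chemistry: compounds 1 (single R enantiomer), 11 and 24 and all reagents are taken as purchased; 14 polymerises readily and is to be used directly after step 9.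

## Route

Step 1
Reactants: 1 (R)-4-(tert-butyldimethylsilyloxy)cyclopent-2-en-1-one
Product: 2 tert-butyldimethyl{[(1R,2R)-2-methyl-4-(trimethylsilyloxy)cyclopent-3-en-1-yl]oxy}silane
Conditions: MeMgBr, CuBr·SMe2 (10 mol %), TMSCl, THF, −78 °C
Reagents that add atoms: methylmagnesium bromide (C[Mg]Br); chlorotrimethylsilane (C[Si](C)(C)Cl)
Why: Copper-catalysed conjugate addition places the methyl group anti to the silyloxy group; silylation in the flask fixes the enolate as the silyl enol ether needed in step 2 and keeps it from equilibrating to the isomer that would expel the silyloxy group. The methyl-bearing centre is removed again in step 2.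

Step 2
Reactants: 2 tert-butyldimethyl{[(1R,2R)-2-methyl-4-(trimethylsilyloxy)cyclopent-3-en-1-yl]oxy}silane
Product: 3 (R)-4-(tert-butyldimethylsilyloxy)-3-methylcyclopent-2-en-1-one
Conditions: Pd(OAc)2 (1.05 equiv), MeCN, rt
Reagents that add atoms: none
Why: Saegusa–Ito oxidation: the silyl enol ether gives a divalent palladium enolate, and β-hydride elimination towards the methyl-bearing carbon restores the enone, now with the methyl group on the β carbon; the silyloxy stereocentre is not involved.

Step 3
Reactants: 3 (R)-4-(tert-butyldimethylsilyloxy)-3-methylcyclopent-2-en-1-one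
Product: 5 (R)-2-bromo-4-(tert-butyldimethylsilyloxy)-3-methylcyclopent-2-en-1-one, via dibromide 4 (not isolated)
Conditions: Br2, CH2Cl2, 0 °C; then Et3N, 0 °C → rt
Reagents that add atoms: bromine (BrBr)
Why: Bromine adds across the enone double bond, and Et3N removes the acidic proton between carbonyl and bromine so that the β bromide leaves (E1cB dehydrobromination), the standard route to α-bromo enones.

Step 4
Reactants: 5 (R)-2-bromo-4-(tert-butyldimethylsilyloxy)-3-methylcyclopent-2-en-1-one
Product: 6 (1R,4R)-2-bromo-4-(tert-butyldimethylsilyloxy)-3-methyl-1-(propan-2-yl)cyclopent-2-en-1-ol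
Conditions: i-PrMgCl, CeCl3, THF, −78 °C
Reagents that add atoms: isopropylmagnesium chloride (CC(C)[Mg]Cl)
Why: Organocerium 1,2-addition to the ketone; the reagent is weakly basic, which suppresses γ-deprotonation and β-hydride reduction. The nucleophile approaches anti to the silyloxy group two carbons away, so the new hydroxyl is cis to it and the later C3 is set as R.

Step 5
Reactants: 6 (1R,4R)-2-bromo-4-(tert-butyldimethylsilyloxy)-3-methyl-1-(propan-2-yl)cyclopent-2-en-1-ol
Product: 7 {[(1R,4R)-2-bromo-4-(tert-butyldimethylsilyloxy)-3-methyl-1-(propan-2-yl)cyclopent-2-en-1-yl]oxy}triethylsilane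
Conditions: TESOTf, 2,6-lutidine, CH2Cl2, −78 → 0 °C
Reagents that add atoms: triethylsilyl trifluoromethanesulfonate (CC[Si](CC)(CC)OS(=O)(=O)C(F)(F)F)
Why: Silyl triflates silylate tertiary alcohols under buffered conditions; the triethylsilyl group is chosen because it can later be removed from this crowded position.

Step 6
Reactants: 7 {[(1R,4R)-2-bromo-4-(tert-butyldimethylsilyloxy)-3-methyl-1-(propan-2-yl)cyclopent-2-en-1-yl]oxy}triethylsilane
Product: 9 1-[(3R,5R)-3-(tert-butyldimethylsilyloxy)-2-methyl-5-(propan-2-yl)-5-(triethylsilyloxy)cyclopent-1-en-1-yl]ethan-1-ol (both carbinol epimers), via alkenyllithium 8 (not isolated)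
Conditions: t-BuLi (2.1 equiv), THF, −78 °C; then MeCHO, −78 °C
Reagents that add atoms: acetaldehyde (CC=O)
Why: Bromine–lithium exchange gives the cyclic alkenyllithium, which adds to the small, reactive aldehyde; the silyloxy group on the far side of the alkene is trans to lithium and cannot migrate. The new carbinol centre is removed in step 7.

Step 7
Reactants: 9 1-[(3R,5R)-3-(tert-butyldimethylsilyloxy)-2-methyl-5-(propan-2-yl)-5-(triethylsilyloxy)cyclopent-1-en-1-yl]ethan-1-ol
Product: 10 1-[(3R,5R)-3-(tert-butyldimethylsilyloxy)-2-methyl-5-(propan-2-yl)-5-(triethylsilyloxy)cyclopent-1-en-1-yl]ethan-1-one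
Conditions: Dess–Martin periodinane, NaHCO3, CH2Cl2, 0 °C → rt
Reagents that add atoms: none
Why: Dess–Martin oxidation of the allylic alcohol to the methyl ketone under buffered, non-epimerising conditions; the silyl ethers are inert.

Step 8
Reactants: 11 methoxyallene (1-methoxypropa-1,2-diene)
Product: 13 tert-butyl(1-methoxypropa-1,2-dien-1-yl)dimethylsilane, via lithioallene 12 (not isolated)
Conditions: n-BuLi, THF, −78 °C; then TBSCl, −78 °C → rt
Reagents that add atoms: tert-butyldimethylsilyl chloride (CC(C)(C)[Si](C)(C)Cl)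
Why: Alkoxyallenes are lithiated at the oxygen-bearing carbon, and the lithio species is silylated on carbon.

Step 9
Reactants: 13 tert-butyl(1-methoxypropa-1,2-dien-1-yl)dimethylsilane
Product: 14 1-[tert-butyl(dimethyl)silyl]prop-2-en-1-one
Conditions: 1 M aq. HCl, THF, 0 °C
Reagents that add atoms: water (O)
Why: Enol ether hydrolysis: protonation at the central allene carbon gives a vinyl-substituted oxocarbenium ion, and addition of water with loss of methanol leaves the acryloylsilane.

Step 10
Reactants: 10 1-[(3R,5R)-3-(tert-butyldimethylsilyloxy)-2-methyl-5-(propan-2-yl)-5-(triethylsilyloxy)cyclopent-1-en-1-yl]ethan-1-one; 14 1-[tert-butyl(dimethyl)silyl]prop-2-en-1-one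
Product: 19 (1R,3R,4R,10R)-1,7-bis(tert-butyldimethylsilyloxy)-10-methyl-3-(propan-2-yl)-3-(triethylsilyloxy)bicyclo[5.3.0]dec-7-en-5-one, via lithium enolate 15 (not isolated), via alkoxide adduct 16 (not isolated), via cyclopropanolate 17 (not isolated), via bicyclic enolate 18 (not isolated)
Conditions: LiN(iPr)2, THF, −78 °C; 14 in THF, −78 → −30 °C; AcOH, −78 °C
Reagents that add atoms: none
Why: LiN(iPr)2 deprotonates the acetyl methyl group of 10, the only kinetically accessible α position, and C6 of enolate 15 adds to the carbonyl of 14 to give alkoxide 16. 1,2-Silyl migration from carbon to oxygen (Brook rearrangement) makes C7 nucleophilic, and it closes onto the C5 carbonyl (3-exo-trig) to the cis-1,2-divinylcyclopropanolate 17. An oxyanion-accelerated [3,3] shift of 17 through a boat transition state cleaves C5–C7 and joins C9 to C10, so the seven-membered ring closes by sigmatropic ring expansion of the three-membered ring and not by direct cyclisation, and enolate 18 results. The closest known reaction type is the Brook rearrangement-mediated [3+4] annulation of acryloylsilanes with lithium enolates of alkenyl methyl ketones. C10 is set in the [3,3] shift: C9 bonds to the α face, anti to the C1 silyloxy group on the neighbouring carbon, a path on which the alkoxide oxygen of 17 lies on the β face beside the C3 silyl ether oxygen. C4 is set when 18 is protonated; the trans-fused ketone 19, with C5 trans to the C3 isopropyl group, is the expected thermodynamic isomer and can be reached by equilibration through the enol if kinetic protonation gives the cis isomer. The step needs regioselective enolisation, which the single α-methyl group secures, and distinct oxygens at C5 and C7, which the enolate and the silyl enol ether provide.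

Step 11
Reactants: 19 (1R,3R,4R,10R)-1,7-bis(tert-butyldimethylsilyloxy)-10-methyl-3-(propan-2-yl)-3-(triethylsilyloxy)bicyclo[5.3.0]dec-7-en-5-one
Product: 20 (1R,3R,4S,5S,10R)-1,7-bis(tert-butyldimethylsilyloxy)-10-methyl-3-(propan-2-yl)-3-(triethylsilyloxy)bicyclo[5.3.0]dec-7-en-5-ol
Conditions: Li, NH3(l), THF, t-BuOH, −78 °C; then NH4Cl
Reagents that add atoms: none
Why: Dissolving-metal reduction of the ketone: the carbanion formed by electron transfer is protonated under thermodynamic control and should give the more stable equatorial alcohol, with C5–H syn-axial to the C10 methyl group and anti to C4–H (5S). A hydride reagent would approach anti to the angular methyl group and give the axial epimer. Isolated silyl enol ethers and silyl ethers are not reduced.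

Step 12
Reactants: 20 (1R,3R,4S,5S,10R)-1,7-bis(tert-butyldimethylsilyloxy)-10-methyl-3-(propan-2-yl)-3-(triethylsilyloxy)bicyclo[5.3.0]dec-7-en-5-ol
Product: 22 (1R,3R,4S,5S,10R)-1-(tert-butyldimethylsilyloxy)-5-hydroxy-10-methyl-3-(propan-2-yl)-3-(triethylsilyloxy)bicyclo[5.3.0]dec-7-en-7-yl trifluoromethanesulfonate, via dilithium alkoxide enolate 21 (not isolated)
Conditions: MeLi (3 equiv), THF, 0 °C → rt; then PhNTf2, −78 → 0 °C
Reagents that add atoms: N-phenylbis(trifluoromethanesulfonimide) (O=S(=O)(N(c1ccccc1)S(=O)(=O)C(F)(F)F)C(F)(F)F)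
Why: MeLi first deprotonates the hydroxyl and then attacks silicon of the enol ether, releasing the C7=C8 lithium enolate regiospecifically with no proton source present; O-triflation of the enolate is faster than triflation of the hindered lithium alkoxide. The alkyl silyl ethers are inert to MeLi.

Step 13
Reactants: 22 (1R,3R,4S,5S,10R)-1-(tert-butyldimethylsilyloxy)-5-hydroxy-10-methyl-3-(propan-2-yl)-3-(triethylsilyloxy)bicyclo[5.3.0]dec-7-en-7-yl trifluoromethanesulfonate
Product: 23 (1R,3R,4S,5S,10R)-1-(tert-butyldimethylsilyloxy)-7,10-dimethyl-3-(propan-2-yl)-3-(triethylsilyloxy)bicyclo[5.3.0]dec-7-en-5-ol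
Conditions: SnMe4, Pd(PPh3)4 (5 mol %), LiCl, DMF, 60 °C
Reagents that add atoms: tetramethylstannane (C[Sn](C)(C)C)
Why: Stille coupling of an alkenyl triflate with zerovalent palladium; the double bond stays at C7=C8, and the neutral conditions tolerate the free hydroxyl and the silyl ethers.

Step 14
Reactants: 23 (1R,3R,4S,5S,10R)-1-(tert-butyldimethylsilyloxy)-7,10-dimethyl-3-(propan-2-yl)-3-(triethylsilyloxy)bicyclo[5.3.0]dec-7-en-5-ol; 24 4-(prop-2-en-1-yloxy)benzoyl chloride
Product: 25 (1R,3R,4S,5S,10R)-1-(tert-butyldimethylsilyloxy)-7,10-dimethyl-3-(propan-2-yl)-3-(triethylsilyloxy)bicyclo[5.3.0]dec-7-en-5-yl 4-(prop-2-en-1-yloxy)benzoate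
Conditions: Et3N, DMAP, CH2Cl2, rt → 40 °C
Reagents that add atoms: none
Why: DMAP-catalysed acylation of the only free hydroxyl; the acylpyridinium intermediate is reactive enough for an equatorial secondary alcohol next to the ring fusion.

Step 15
Reactants: 25 (1R,3R,4S,5S,10R)-1-(tert-butyldimethylsilyloxy)-7,10-dimethyl-3-(propan-2-yl)-3-(triethylsilyloxy)bicyclo[5.3.0]dec-7-en-5-yl 4-(prop-2-en-1-yloxy)benzoate
Product: 26 (1R,3R,4S,5S,10R)-1,3-dihydroxy-7,10-dimethyl-3-(propan-2-yl)bicyclo[5.3.0]dec-7-en-5-yl 4-(prop-2-en-1-yloxy)benzoate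
Conditions: HF·pyridine, pyridine, THF, 0 °C → rt
Reagents that add atoms: none
Why: Buffered acidic fluoride cleaves both alkyl silyl ethers; unlike basic fluoride it does not generate the C3 alkoxide next to the C5 ester, so acyl migration is avoided, and the allyl ether is inert.

Step 16
Reactants: 26 (1R,3R,4S,5S,10R)-1,3-dihydroxy-7,10-dimethyl-3-(propan-2-yl)bicyclo[5.3.0]dec-7-en-5-yl 4-(prop-2-en-1-yloxy)benzoate
Product: 27 (3R,4S,5S,10R)-3-hydroxy-7,10-dimethyl-1-oxo-3-(propan-2-yl)bicyclo[5.3.0]dec-7-en-5-yl 4-(prop-2-en-1-yloxy)benzoate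
Conditions: Dess–Martin periodinane, NaHCO3, CH2Cl2, 0 °C → rt
Reagents that add atoms: none
Why: Only the secondary C1 alcohol can be oxidised; the buffered neutral conditions spare the β-hydroxy ketone from dehydration and retro-aldol cleavage.

Step 17
Reactants: 27 (3R,4S,5S,10R)-3-hydroxy-7,10-dimethyl-1-oxo-3-(propan-2-yl)bicyclo[5.3.0]dec-7-en-5-yl 4-(prop-2-en-1-yloxy)benzoate
Product: 28 (1S,3R,4S,5S,10R)-1,3-dihydroxy-7,10-dimethyl-3-(propan-2-yl)bicyclo[5.3.0]dec-7-en-5-yl 4-(prop-2-en-1-yloxy)benzoate
Conditions: Me4NBH(OAc)3, MeCN–AcOH, −20 °C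
Reagents that add atoms: none
Why: Evans–Saksena reduction: the β hydroxyl at C3 exchanges with an acetoxy group on boron, and the alkoxyborohydride delivers hydride to the β face of the C1 carbonyl through a six-membered transition state, so the new hydroxyl is α and trans to the C3 hydroxyl (1S). The reagent does not reduce esters or unactivated ketones without the directing hydroxyl.

Step 18
Reactants: 28 (1S,3R,4S,5S,10R)-1,3-dihydroxy-7,10-dimethyl-3-(propan-2-yl)bicyclo[5.3.0]dec-7-en-5-yl 4-(prop-2-en-1-yloxy)benzoate
Product: 29 (1S,3R,4S,5S,10R)-1-acetoxy-3-hydroxy-7,10-dimethyl-3-(propan-2-yl)bicyclo[5.3.0]dec-7-en-5-yl 4-(prop-2-en-1-yloxy)benzoate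
Conditions: Ac2O (1.5 equiv), pyridine, DMAP (cat.), CH2Cl2, 0 °C → rt
Reagents that add atoms: acetic anhydride (CC(=O)OC(C)=O)
Why: Acetylation of the secondary alcohol; the hindered tertiary C3 hydroxyl is not acylated under these mild conditions and the phenol is still protected.

Step 19
Reactants: 29 (1S,3R,4S,5S,10R)-1-acetoxy-3-hydroxy-7,10-dimethyl-3-(propan-2-yl)bicyclo[5.3.0]dec-7-en-5-yl 4-(prop-2-en-1-yloxy)benzoate
Product: 30 (1S,3R,4S,5S,10R)-1-acetoxy-3-hydroxy-7,10-dimethyl-3-(propan-2-yl)bicyclo[5.3.0]dec-7-en-5-yl 4-hydroxybenzoate (CNP0275279.1)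
Conditions: Pd(PPh3)4 (5 mol %), morpholine, THF, rt
Reagents that add atoms: none
Why: Zerovalent palladium ionises the aryl allyl ether to a π-allyl complex with the acyl-stabilised phenoxide as leaving group, and morpholine traps the allyl group; neither ester, the tertiary alcohol nor the ring alkene reacts.

## Compound list

1 | (R)-4-(tert-butyldimethylsilyloxy)cyclopent-2-en-1-one | O=C1C=C[C@H](O[Si](C)(C)C(C)(C)C)C1 | starting material
2 | tert-butyldimethyl{[(1R,2R)-2-methyl-4-(trimethylsilyloxy)cyclopent-3-en-1-yl]oxy}silane (methyl trans to silyloxy) | C[Si](C)(C)OC1=C[C@@H](C)[C@H](O[Si](C)(C)C(C)(C)C)C1 | intermediate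
3 | (R)-4-(tert-butyldimethylsilyloxy)-3-methylcyclopent-2-en-1-one | O=C1C=C(C)[C@H](O[Si](C)(C)C(C)(C)C)C1 | intermediate
4 | (4R)-2,3-dibromo-4-(tert-butyldimethylsilyloxy)-3-methylcyclopentan-1-one (trans dibromide, C2 and C3 not defined) | O=C1C(Br)C(C)(Br)[C@H](O[Si](C)(C)C(C)(C)C)C1 | intermediate (not isolated)
5 | (R)-2-bromo-4-(tert-butyldimethylsilyloxy)-3-methylcyclopent-2-en-1-one | O=C1C(Br)=C(C)[C@H](O[Si](C)(C)C(C)(C)C)C1 | intermediate
6 | (1R,4R)-2-bromo-4-(tert-butyldimethylsilyloxy)-3-methyl-1-(propan-2-yl)cyclopent-2-en-1-ol (OH cis to OSi) | BrC1=C(C)[C@H](O[Si](C)(C)C(C)(C)C)C[C@@]1(O)C(C)C | intermediate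
7 | {[(1R,4R)-2-bromo-4-(tert-butyldimethylsilyloxy)-3-methyl-1-(propan-2-yl)cyclopent-2-en-1-yl]oxy}triethylsilane | BrC1=C(C)[C@H](O[Si](C)(C)C(C)(C)C)C[C@@]1(O[Si](CC)(CC)CC)C(C)C | intermediate
8 | [(3R,5R)-3-(tert-butyldimethylsilyloxy)-2-methyl-5-(propan-2-yl)-5-(triethylsilyloxy)cyclopent-1-en-1-yl]lithium | [Li]C1=C(C)[C@H](O[Si](C)(C)C(C)(C)C)C[C@@]1(O[Si](CC)(CC)CC)C(C)C | intermediate (not isolated)
9 | 1-[(3R,5R)-3-(tert-butyldimethylsilyloxy)-2-methyl-5-(propan-2-yl)-5-(triethylsilyloxy)cyclopent-1-en-1-yl]ethan-1-ol (both carbinol epimers) | CC(O)C1=C(C)[C@H](O[Si](C)(C)C(C)(C)C)C[C@@]1(O[Si](CC)(CC)CC)C(C)C | intermediate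
10 | 1-[(3R,5R)-3-(tert-butyldimethylsilyloxy)-2-methyl-5-(propan-2-yl)-5-(triethylsilyloxy)cyclopent-1-en-1-yl]ethan-1-one | CC(=O)C1=C(C)[C@H](O[Si](C)(C)C(C)(C)C)C[C@@]1(O[Si](CC)(CC)CC)C(C)C | intermediate (precursor of the key step)
11 | methoxyallene | COC=C=C | starting material
12 | (1-methoxypropa-1,2-dien-1-yl)lithium | COC([Li])=C=C | intermediate (not isolated)
13 | tert-butyl(1-methoxypropa-1,2-dien-1-yl)dimethylsilane | COC(=C=C)[Si](C)(C)C(C)(C)C | intermediate
14 | 1-[tert-butyl(dimethyl)silyl]prop-2-en-1-one | C=CC(=O)[Si](C)(C)C(C)(C)C | intermediate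
15 | lithium 1-[(3R,5R)-3-(tert-butyldimethylsilyloxy)-2-methyl-5-(propan-2-yl)-5-(triethylsilyloxy)cyclopent-1-en-1-yl]ethen-1-olate | C=C(O[Li])C1=C(C)[C@H](O[Si](C)(C)C(C)(C)C)C[C@@]1(O[Si](CC)(CC)CC)C(C)C | intermediate (not isolated)
16 | lithium 3-[tert-butyl(dimethyl)silyl]-1-[(3R,5R)-3-(tert-butyldimethylsilyloxy)-2-methyl-5-(propan-2-yl)-5-(triethylsilyloxy)cyclopent-1-en-1-yl]-1-oxopent-4-en-3-olate (carbinol carbon not defined) | C=CC(O[Li])(CC(=O)C1=C(C)[C@H](O[Si](C)(C)C(C)(C)C)C[C@@]1(O[Si](CC)(CC)CC)C(C)C)[Si](C)(C)C(C)(C)C | intermediate (not isolated)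
17 | lithium (1R,2S)-2-(tert-butyldimethylsilyloxy)-2-ethenyl-1-[(3R,5R)-3-(tert-butyldimethylsilyloxy)-2-methyl-5-(propan-2-yl)-5-(triethylsilyloxy)cyclopent-1-en-1-yl]cyclopropan-1-olate (vinyl and cyclopentenyl cis) | C=C[C@@]1(O[Si](C)(C)C(C)(C)C)C[C@@]1(O[Li])C2=C(C)[C@H](O[Si](C)(C)C(C)(C)C)C[C@@]2(O[Si](CC)(CC)CC)C(C)C | intermediate (not isolated)
18 | lithium (1R,3R,10R)-1,7-bis(tert-butyldimethylsilyloxy)-10-methyl-3-(propan-2-yl)-3-(triethylsilyloxy)bicyclo[5.3.0]deca-4,7-dien-5-olate | CC(C)(C)[Si](C)(C)O[C@@H]1C[C@@](O[Si](CC)(CC)CC)(C(C)C)C2=C(O[Li])CC(O[Si](C)(C)C(C)(C)C)=CC[C@@]12C | intermediate (not isolated)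
19 | (1R,3R,4R,10R)-1,7-bis(tert-butyldimethylsilyloxy)-10-methyl-3-(propan-2-yl)-3-(triethylsilyloxy)bicyclo[5.3.0]dec-7-en-5-one (trans-fused) | CC(C)(C)[Si](C)(C)O[C@@H]1C[C@@](O[Si](CC)(CC)CC)(C(C)C)[C@@H]2C(=O)CC(O[Si](C)(C)C(C)(C)C)=CC[C@@]12C | intermediate (product of the key step)
20 | (1R,3R,4S,5S,10R)-1,7-bis(tert-butyldimethylsilyloxy)-10-methyl-3-(propan-2-yl)-3-(triethylsilyloxy)bicyclo[5.3.0]dec-7-en-5-ol | CC(C)(C)[Si](C)(C)O[C@@H]1C[C@@](O[Si](CC)(CC)CC)(C(C)C)[C@@H]2[C@@H](O)CC(O[Si](C)(C)C(C)(C)C)=CC[C@@]12C | intermediate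
21 | dilithium (1R,3R,4S,5S,10R)-1-(tert-butyldimethylsilyloxy)-10-methyl-3-(propan-2-yl)-3-(triethylsilyloxy)bicyclo[5.3.0]dec-7-ene-5,7-bis(olate) | CC(C)(C)[Si](C)(C)O[C@@H]1C[C@@](O[Si](CC)(CC)CC)(C(C)C)[C@@H]2[C@@H](O[Li])CC(O[Li])=CC[C@@]12C | intermediate (not isolated)
22 | (1R,3R,4S,5S,10R)-1-(tert-butyldimethylsilyloxy)-5-hydroxy-10-methyl-3-(propan-2-yl)-3-(triethylsilyloxy)bicyclo[5.3.0]dec-7-en-7-yl trifluoromethanesulfonate | CC(C)(C)[Si](C)(C)O[C@@H]1C[C@@](O[Si](CC)(CC)CC)(C(C)C)[C@@H]2[C@@H](O)CC(OS(=O)(=O)C(F)(F)F)=CC[C@@]12C | intermediate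
23 | (1R,3R,4S,5S,10R)-1-(tert-butyldimethylsilyloxy)-7,10-dimethyl-3-(propan-2-yl)-3-(triethylsilyloxy)bicyclo[5.3.0]dec-7-en-5-ol | CC(C)(C)[Si](C)(C)O[C@@H]1C[C@@](O[Si](CC)(CC)CC)(C(C)C)[C@@H]2[C@@H](O)CC(C)=CC[C@@]12C | intermediate
24 | 4-(prop-2-en-1-yloxy)benzoyl chloride | C=CCOc1ccc(C(=O)Cl)cc1 | starting material
25 | (1R,3R,4S,5S,10R)-1-(tert-butyldimethylsilyloxy)-7,10-dimethyl-3-(propan-2-yl)-3-(triethylsilyloxy)bicyclo[5.3.0]dec-7-en-5-yl 4-(prop-2-en-1-yloxy)benzoate | CC(C)(C)[Si](C)(C)O[C@@H]1C[C@@](O[Si](CC)(CC)CC)(C(C)C)[C@@H]2[C@@H](OC(=O)c3ccc(OCC=C)cc3)CC(C)=CC[C@@]12C | intermediate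
26 | (1R,3R,4S,5S,10R)-1,3-dihydroxy-7,10-dimethyl-3-(propan-2-yl)bicyclo[5.3.0]dec-7-en-5-yl 4-(prop-2-en-1-yloxy)benzoate | O[C@@H]1C[C@@](O)(C(C)C)[C@@H]2[C@@H](OC(=O)c3ccc(OCC=C)cc3)CC(C)=CC[C@@]12C | intermediate
27 | (3R,4S,5S,10R)-3-hydroxy-7,10-dimethyl-1-oxo-3-(propan-2-yl)bicyclo[5.3.0]dec-7-en-5-yl 4-(prop-2-en-1-yloxy)benzoate | O=C1C[C@@](O)(C(C)C)[C@@H]2[C@@H](OC(=O)c3ccc(OCC=C)cc3)CC(C)=CC[C@@]12C | intermediate
28 | (1S,3R,4S,5S,10R)-1,3-dihydroxy-7,10-dimethyl-3-(propan-2-yl)bicyclo[5.3.0]dec-7-en-5-yl 4-(prop-2-en-1-yloxy)benzoate | O[C@H]1C[C@@](O)(C(C)C)[C@@H]2[C@@H](OC(=O)c3ccc(OCC=C)cc3)CC(C)=CC[C@@]12C | intermediate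
29 | (1S,3R,4S,5S,10R)-1-acetoxy-3-hydroxy-7,10-dimethyl-3-(propan-2-yl)bicyclo[5.3.0]dec-7-en-5-yl 4-(prop-2-en-1-yloxy)benzoate | CC(=O)O[C@H]1C[C@@](O)(C(C)C)[C@@H]2[C@@H](OC(=O)c3ccc(OCC=C)cc3)CC(C)=CC[C@@]12C | intermediate
30 | (1S,3R,4S,5S,10R)-1-acetoxy-3-hydroxy-7,10-dimethyl-3-(propan-2-yl)bicyclo[5.3.0]dec-7-en-5-yl 4-hydroxybenzoate | CC(=O)O[C@H]1C[C@@](O)(C(C)C)[C@@H]2[C@@H](OC(=O)c3ccc(O)cc3)CC(C)=CC[C@@]12C | target

## Step count and least certain steps

Total: 19 steps. Longest linear sequence: 17 steps (steps 1–7, then 10–19, from compound 1). The acylsilane branch is 2 steps (8 and 9) and joins at step 10.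

**Step 10 (key step).** Three processes can fail.
- The [3,3] shift is slowed by the fully substituted C10 terminus, whose methyl group must point over the three-membered ring in the boat, so that cyclopropanolate 17 may be diverted into ring opening and protonation.
- Facial selectivity at C10 may be incomplete, because the α isopropyl group on C3 opposes the directing effect of the C1 silyloxy group.
- Enolate 18 may expel the C3 silyloxy group or be protonated at C4 without selectivity; a cis-fused ketone would then need equilibration with catalytic DBU, at the risk of the same elimination.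

Fallback, the same ring construction without anions: ketone 10 is converted with LiN(iPr)2 and TBSCl into the 2-silyloxydiene F1. Rh2(OAc)4-catalysed decomposition of methyl 2-diazobut-3-enoate cyclopropanates its terminal enol ether alkene, and the neutral cis-divinylcyclopropane is heated until the Cope rearrangement to the cycloheptadiene ester F2 is complete. DIBAL-H gives the allylic alcohol F3, mesylation followed by LiBHEt3 gives the C7 methyl compound F4, and buffered fluoride (TBAF, AcOH) releases the ketone F5. The dissolving-metal reduction of step 11 then rejoins the route at 23.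

**Step 11.** Electron-transfer reduction may give a mixture at C5 or return ketone through enolisation, and the lithium amide formed may trigger loss of the C3 silyloxy group. Fallback: from 19, NaBH4 is expected to attack anti to the angular methyl group and give the axial 5R alcohol F6. A Mitsunobu reaction with 4-nitrobenzoic acid (PPh3, DIAD) inverts C5 to the 4-nitrobenzoate F7, and DIBAL-H at −78 °C releases 20.

**Step 12.** Cleavage of the tert-butyldimethylsilyl enol ether by MeLi may be slow, and any C7 ketone formed in the flask lets the enolate equilibrate towards C6 and give the regioisomeric triflate. Fallback by a Shapiro reaction: from 20, TBAF buffered with AcOH removes only the enol silyl group to give the β-hydroxy ketone F8, and 2,4,6-triisopropylbenzenesulfonyl hydrazide gives the hydrazone F9. Excess n-BuLi deprotonates C8, the less hindered α carbon, the alkenyllithium is quenched with MeI, and the route is rejoined at 23.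

**Step 4.** Facial selectivity rests on a silyloxy group two carbons from the carbonyl and may be modest; γ-deprotonation of the enone and bromine–metal exchange compete. Fallback from the chiral pool, which takes C3 from a terpene instead of creating it:
- (S)-terpinen-4-ol F10 is hydroxylated with SeO2 and t-BuOOH at the ring CH2 next to the methyl-bearing alkene carbon to give the cis-diol F11. The ene reaction and [2,3] shift involve no allylic transposition, and delivery is pseudoaxial, cis to the tertiary hydroxyl.
- TBSCl and imidazole give the secondary silyl ether F12, and TESOTf gives the bis-silyl ether F13.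
- Ozonolysis (O3, then PPh3) gives the keto aldehyde F14.
- Piperidinium acetate closes the aldehyde enamine onto the methyl ketone and dehydrates to the cyclopentene aldehyde F15, and MeMgBr then gives 9.

This sequence is not the main line because the enamine of F14 carries a β silyloxy group that can be expelled and the α-silyloxy ketone centre can epimerise.

**Step 17.** Intermolecular hydride attack on the α face, or slow reaction of the hindered ketone, would return the β alcohol. Fallback without the ketone: a Mitsunobu reaction of diol 26 with AcOH (PPh3, DIAD) displaces the secondary C1 hydroxyl with inversion and gives acetate 29 directly; the tertiary hydroxyl does not react and no new compound is made.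

Further compounds
F1 | step 10 | tert-butyl({1-[(3R,5R)-3-(tert-butyldimethylsilyloxy)-2-methyl-5-(propan-2-yl)-5-(triethylsilyloxy)cyclopent-1-en-1-yl]ethenyl}oxy)dimethylsilane | C=C(O[Si](C)(C)C(C)(C)C)C1=C(C)[C@H](O[Si](C)(C)C(C)(C)C)C[C@@]1(O[Si](CC)(CC)CC)C(C)C
F2 | step 10 | methyl (1R,3R,10R)-1,5-bis(tert-butyldimethylsilyloxy)-10-methyl-3-(propan-2-yl)-3-(triethylsilyloxy)bicyclo[5.3.0]deca-4,7-diene-7-carboxylate | CC(C)(C)[Si](C)(C)O[C@@H]1C[C@@](O[Si](CC)(CC)CC)(C(C)C)C2=C(O[Si](C)(C)C(C)(C)C)CC(C(=O)OC)=CC[C@@]12C
F3 | step 10 | [(1R,3R,10R)-1,5-bis(tert-butyldimethylsilyloxy)-10-methyl-3-(propan-2-yl)-3-(triethylsilyloxy)bicyclo[5.3.0]deca-4,7-dien-7-yl]methanol | CC(C)(C)[Si](C)(C)O[C@@H]1C[C@@](O[Si](CC)(CC)CC)(C(C)C)C2=C(O[Si](C)(C)C(C)(C)C)CC(CO)=CC[C@@]12C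
F4 | step 10 | (1R,3R,10R)-1,5-bis(tert-butyldimethylsilyloxy)-7,10-dimethyl-3-(propan-2-yl)-3-(triethylsilyloxy)bicyclo[5.3.0]deca-4,7-diene | CC(C)(C)[Si](C)(C)O[C@@H]1C[C@@](O[Si](CC)(CC)CC)(C(C)C)C2=C(O[Si](C)(C)C(C)(C)C)CC(C)=CC[C@@]12C
F5 | step 10 | (1R,3R,4R,10R)-1-(tert-butyldimethylsilyloxy)-7,10-dimethyl-3-(propan-2-yl)-3-(triethylsilyloxy)bicyclo[5.3.0]dec-7-en-5-one | CC(C)(C)[Si](C)(C)O[C@@H]1C[C@@](O[Si](CC)(CC)CC)(C(C)C)[C@@H]2C(=O)CC(C)=CC[C@@]12C
F6 | step 11 | (1R,3R,4S,5R,10R)-1,7-bis(tert-butyldimethylsilyloxy)-10-methyl-3-(propan-2-yl)-3-(triethylsilyloxy)bicyclo[5.3.0]dec-7-en-5-ol (axial C5 epimer of 20) | CC(C)(C)[Si](C)(C)O[C@@H]1C[C@@](O[Si](CC)(CC)CC)(C(C)C)[C@@H]2[C@H](O)CC(O[Si](C)(C)C(C)(C)C)=CC[C@@]12C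
F7 | step 11 | (1R,3R,4S,5S,10R)-1,7-bis(tert-butyldimethylsilyloxy)-10-methyl-3-(propan-2-yl)-3-(triethylsilyloxy)bicyclo[5.3.0]dec-7-en-5-yl 4-nitrobenzoate | CC(C)(C)[Si](C)(C)O[C@@H]1C[C@@](O[Si](CC)(CC)CC)(C(C)C)[C@@H]2[C@@H](OC(=O)c3ccc(cc3)[N+](=O)[O-])CC(O[Si](C)(C)C(C)(C)C)=CC[C@@]12C
F8 | step 12 | (1R,3R,4S,5S,10R)-1-(tert-butyldimethylsilyloxy)-5-hydroxy-10-methyl-3-(propan-2-yl)-3-(triethylsilyloxy)bicyclo[5.3.0]decan-7-one | CC(C)(C)[Si](C)(C)O[C@@H]1C[C@@](O[Si](CC)(CC)CC)(C(C)C)[C@@H]2[C@@H](O)CC(=O)CC[C@@]12C
F9 | step 12 | 2,4,6-triisopropylbenzenesulfonyl hydrazone of F8 at C7 | CC(C)(C)[Si](C)(C)O[C@@H]1C[C@@](O[Si](CC)(CC)CC)(C(C)C)[C@@H]2[C@@H](O)CC(=NNS(=O)(=O)c3c(C(C)C)cc(C(C)C)cc3C(C)C)CC[C@@]12C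
F10 | step 4 | (S)-terpinen-4-ol | CC1=CC[C@](O)(C(C)C)CC1
F11 | step 4 | (1R,5R)-2-methyl-5-(propan-2-yl)cyclohex-2-ene-1,5-diol (cis diol) | CC1=CC[C@](O)(C(C)C)C[C@H]1O
F12 | step 4 | (1R,5R)-5-(tert-butyldimethylsilyloxy)-4-methyl-1-(propan-2-yl)cyclohex-3-en-1-ol | CC1=CC[C@](O)(C(C)C)C[C@H]1O[Si](C)(C)C(C)(C)C
F13 | step 4 | tert-butyldimethylsilyl and triethylsilyl bis-ether of F11 (secondary O–TBS, tertiary O–TES) | CC1=CC[C@](O[Si](CC)(CC)CC)(C(C)C)C[C@H]1O[Si](C)(C)C(C)(C)C
F14 | step 4 | 5-(tert-butyldimethylsilyloxy)-6-oxo-3-(propan-2-yl)-3-(triethylsilyloxy)heptanal (configuration as in the SMILES) | CC(=O)[C@H](O[Si](C)(C)C(C)(C)C)C[C@@](CC=O)(O[Si](CC)(CC)CC)C(C)C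
F15 | step 4 | (3R,5R)-3-(tert-butyldimethylsilyloxy)-2-methyl-5-(propan-2-yl)-5-(triethylsilyloxy)cyclopent-1-ene-1-carbaldehyde | O=CC1=C(C)[C@H](O[Si](C)(C)C(C)(C)C)C[C@@]1(O[Si](CC)(CC)CC)C(C)C
F0 | step 17 | none | none
A1 | alternative 1 | endo Diels–Alder adduct, methyl 5-(tert-butyldimethylsilyloxy)-1,4-dimethyl-6-(2-methylpropanoyl)cyclohex-3-ene-1-carboxylate (configuration as in the SMILES) | COC(=O)[C@]1(C)CC=C(C)[C@@H](O[Si](C)(C)C(C)(C)C)[C@H]1C(=O)C(C)C
A2 | alternative 1 | (E)-tert-butyl(dimethyl)[(2-methylbuta-1,3-dien-1-yl)oxy]silane | C=C/C(C)=C/O[Si](C)(C)C(C)(C)C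
A3 | alternative 1 | methyl (E)-2,5-dimethyl-4-oxohex-2-enoate | COC(=O)/C(C)=C/C(=O)C(C)C
A4 | alternative 2 | trans-fused bicyclic enone, 5-(tert-butyldimethylsilyloxy)-7,10-dimethylbicyclo[5.3.0]deca-1,7-dien-3-one (configuration as in the SMILES) | C1=CC(=O)[C@@H]2[C@H](O[Si](C)(C)C(C)(C)C)CC(C)=CC[C@@]12C
A5 | alternative 2 | (E)-1-[(7R)-7-(tert-butyldimethylsilyloxy)-2,5-dimethylcyclohepta-1,4-dien-1-yl]-3-(trimethylsilyl)prop-2-en-1-one | C[Si](C)(C)/C=C/C(=O)C1=C(C)CC=C(C)C[C@H]1O[Si](C)(C)C(C)(C)C
A6 | alternative 3 | (3R,4S,5S,10R)-7,10-dimethyl-1-oxo-3-(propan-2-yl)-3-(triethylsilyloxy)bicyclo[5.3.0]dec-7-en-5-yl 4-(tert-butyldimethylsilyloxy)benzoate | O=C1C[C@@](O[Si](CC)(CC)CC)(C(C)C)[C@@H]2[C@@H](OC(=O)c3ccc(O[Si](C)(C)C(C)(C)C)cc3)CC(C)=CC[C@@]12C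
A7 | alternative 3 | diazomethyl ketone on C10 of the cycloheptene bearing the C4 side chain CH(OSiEt3)(i-Pr) (configuration as in the SMILES) | [N-]=[N+]=CC(=O)[C@]1(C)CC=C(C)C[C@H](OC(=O)c2ccc(O[Si](C)(C)C(C)(C)C)cc2)[C@H]1[C@H](O[Si](CC)(CC)CC)C(C)C
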